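**Retrosynthetic overview**

- The target comes from its bis(silyl) ether (TIPS on the ring-A phenol, TBS on ring B) by one global desilylation.
- Key disconnection: ring A (bonds C6–C7 and C8–C8a, chroman numbering) and the pyran O1–C2 bond are taken apart together. This gives a Chan-type 1-methoxy-1,3-bis(silyloxy)diene carrying the (R)-epoxy-prenyl side chain and a 3-methoxy ynone that already carries the whole (E)-4-silyloxycinnamoyl arm.
- The diene comes from methyl acetoacetate and prenyl bromide (C-alkylation, O-silylation, Shi epoxidation as the only stereo-defining event, γ-silylation).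
- The ynone comes from 4-silyloxybenzaldehyde (Horner–Wadsworth–Emmons to the Weinreb cinnamamide) and lithium methoxyacetylide made from chloroacetaldehyde dimethyl acetal.
- Ring order: ring B is bought; ring A is made by [4+2] cycloaddition/aromatisation, and the pyran ring closes directly afterwards in the same flask by 6-endo opening of the epoxide by the one phenol that the aromatisation sets free.

Assumption: the stereocentre is read as (3R) in chroman numbering, and silyl-protected 4-hydroxybenzaldehyde, the Weinreb-amide phosphonate and the D-fructose-derived epoxidation ketone are treated as catalogue chemicals.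

**Route**

Step 1
Reactants: 1 methyl acetoacetate; 2 prenyl bromide (1-bromo-3-methylbut-2-ene)
Product: 3 methyl 2-acetyl-5-methylhex-4-enoate (racemic)
Conditions: 1 (2 equiv), K2CO3, acetone, reflux
Reagents that add atoms: none
Why: Acetoacetic ester alkylation, in which the K2CO3-generated enolate of the β-keto ester is C-alkylated by the allylic bromide in an SN2 reaction, an excess of 1 holding back dialkylation.

Step 2
Reactants: 3 methyl 2-acetyl-5-methylhex-4-enoate
Product: 4 methyl 5-methyl-2-{1-[(triisopropylsilyl)oxy]ethylidene}hex-4-enoate (E/Z mixture)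
Conditions: NaH (1.1 equiv), THF, 0 °C; then TIPSOTf (1.1 equiv), −78 → 0 °C
Reagents that add atoms: triisopropylsilyl trifluoromethanesulfonate (TIPSOTf), CC(C)[Si](C(C)C)(C(C)C)OS(=O)(=O)C(F)(F)F
Why: O-silylation of a β-keto ester enolate, in which the hard silyl triflate traps the sodium enolate on the ketone oxygen to give the conjugated β-silyloxy enoate (either double-bond geometry serves), which removes the acidic 1,3-dicarbonyl proton before the oxidation and later becomes the robust TIPS ether that keeps one ring-A oxygen capped.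

Step 3
Reactants: 4 methyl 5-methyl-2-{1-[(triisopropylsilyl)oxy]ethylidene}hex-4-enoate
Product: 5 methyl 2-{[(2R)-3,3-dimethyloxiran-2-yl]methyl}-3-[(triisopropylsilyl)oxy]but-2-enoate (E/Z mixture)
Conditions: 1,2:4,5-di-O-isopropylidene-β-D-erythro-2,3-hexodiulo-2,6-pyranose (D-fructose-derived Shi ketone, 0.3 equiv), KHSO5 (as Oxone, 1.4 equiv), K2CO3, Bu4NHSO4 (cat), MeCN/CH2(OMe)2/aq Na2B4O7 buffer (pH 10.5), 0 °C, 2 h
Reagents that add atoms: potassium peroxymonosulfate (KHSO5, active component of Oxone), [K+].[O-]S(=O)(=O)OO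
Why: Shi asymmetric epoxidation, in which the chiral dioxirane formed from the D-fructose-derived ketone transfers oxygen to the electron-rich trisubstituted prenyl alkene through the spiro transition state and so sets the (R) epoxide carbon (about 90 % ee expected), while the tetrasubstituted, ester-conjugated and TIPS-shielded enol ether alkene is too hindered and electron-poor to compete.

Step 4
Reactants: 5 methyl 2-{[(2R)-3,3-dimethyloxiran-2-yl]methyl}-3-[(triisopropylsilyl)oxy]but-2-enoate
Product: 6 {[2-{[(2R)-3,3-dimethyloxiran-2-yl]methyl}-1-methoxy-3-[(triisopropylsilyl)oxy]buta-1,3-dien-1-yl]oxy}trimethylsilane (used crude)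
Conditions: LiN(iPr)2 (1.2 equiv), THF, −78 °C; TMSCl (1.5 equiv), −78 → 0 °C; concentrate, pentane, filter
Reagents that add atoms: chlorotrimethylsilane (TMSCl), C[Si](C)(C)Cl
Why: Vinylogous (γ) deprotonation of the β-silyloxy enoate and O-silylation of the resulting dienolate, the standard second stage of a Chan-type 1-methoxy-1,3-bis(silyloxy)diene synthesis, which the epoxide survives at −78 °C.

Step 5
Reactants: 7 4-[(tert-butyldimethylsilyl)oxy]benzaldehyde; 8 diethyl {2-[methoxy(methyl)amino]-2-oxoethyl}phosphonate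
Product: 9 (2E)-3-{4-[(tert-butyldimethylsilyl)oxy]phenyl}-N-methoxy-N-methylprop-2-enamide
Conditions: 8, NaH (1.1 equiv), THF, 0 °C; then 7, 0 °C → rt
Reagents that add atoms: none
Why: Horner–Wadsworth–Emmons olefination with a stabilised Weinreb-amide phosphonate, which gives the (E)-enamide with high selectivity under mild conditions that leave the aryl silyl ether intact.

Step 6
Reactants: 9 (2E)-3-{4-[(tert-butyldimethylsilyl)oxy]phenyl}-N-methoxy-N-methylprop-2-enamide; 10 2-chloro-1,1-dimethoxyethane (chloroacetaldehyde dimethyl acetal)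
Product: 12 (4E)-5-{4-[(tert-butyldimethylsilyl)oxy]phenyl}-1-methoxypent-4-en-1-yn-3-one, via lithium methoxyacetylide 11 (not isolated)
Conditions: 10, LiNEt2 (3 equiv per 10), THF, 0 °C, 2 h; then 9, −78 → −40 °C; inverse quench into cold pH 7 phosphate buffer
Reagents that add atoms: none
Why: Twofold base-induced elimination (of MeOH and HCl) from the chloroacetal and deprotonation give lithium methoxyacetylide, whose single addition to the Weinreb amide stops at the chelated tetrahedral intermediate (Weinreb ketone synthesis) and releases the ynone only on the cold buffered quench that also ties up the amines as salts.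

Step 7
Reactants: 6 {[2-{[(2R)-3,3-dimethyloxiran-2-yl]methyl}-1-methoxy-3-[(triisopropylsilyl)oxy]buta-1,3-dien-1-yl]oxy}trimethylsilane; 12 (4E)-5-{4-[(tert-butyldimethylsilyl)oxy]phenyl}-1-methoxypent-4-en-1-yn-3-one
Product: 15 (2E)-3-{4-[(tert-butyldimethylsilyl)oxy]phenyl}-1-[(3R)-3-hydroxy-7-methoxy-2,2-dimethyl-5-[(triisopropylsilyl)oxy]-3,4-dihydro-2H-chromen-8-yl]prop-2-en-1-one, via cyclohexa-1,4-diene cycloadduct 13 (not isolated), via epoxy phenol 14 (not isolated)
Conditions: 12 (1.0 equiv), 6 (1.5 equiv), PhMe, rt → 60 °C, 16 h; then CH2Cl2, (1S)-(+)-camphor-10-sulfonic acid (0.2 equiv), 0 °C → rt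
Reagents that add atoms: none
Why: Proposed new method: the nucleophilic CH2 terminus of the Chan-type 1-methoxy-1,3-bis(silyloxy)diene bonds to the methoxy-bearing β-carbon of the ynone and the ketene-acetal carbon to the α-carbon (normal-demand Diels–Alder regiochemistry, which places the acyl group between the OMe carbon and the new phenol carbon), acid then collapses the mixed methyl/trimethylsilyl ketal of cycloadduct 13 with loss of MeOSiMe3 to aromatise ring A to the single free phenol 14 (the other ring-A oxygen stays capped as the TIPS ether), and this phenol opens the protonated epoxide at its tertiary carbon in 6-endo fashion to close the pyran ring while the C–O bond at the (R) carbinol carbon is never broken; the closest known reaction types are the Diels–Alder benzannulation of Chan/Brassard silyloxydienes with alkynones and the acid-mediated cyclisation of ortho-(2,3-epoxy-3-methylbutyl)phenols to 2,2-dimethylchroman-3-ols.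

Step 8
Reactants: 15 (2E)-3-{4-[(tert-butyldimethylsilyl)oxy]phenyl}-1-[(3R)-3-hydroxy-7-methoxy-2,2-dimethyl-5-[(triisopropylsilyl)oxy]-3,4-dihydro-2H-chromen-8-yl]prop-2-en-1-one
Product: 16 (2E)-1-[(3R)-3,5-dihydroxy-7-methoxy-2,2-dimethyl-3,4-dihydro-2H-chromen-8-yl]-3-(4-hydroxyphenyl)prop-2-en-1-one
Conditions: Bu4NF (2.5 equiv), AcOH (2.5 equiv), THF, 0 °C → rt
Reagents that add atoms: none
Why: Fluoride-mediated desilylation of both aryl silyl ethers (Si–F bond formation), buffered with AcOH so that the phenoxides are protonated as they form and the enone and the (R) carbinol are left untouched.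

**Compound list**

1 | methyl acetoacetate (methyl 3-oxobutanoate) | CC(=O)CC(=O)OC | starting material
2 | prenyl bromide (1-bromo-3-methylbut-2-ene) | CC(C)=CCBr | starting material
3 | methyl 2-acetyl-5-methylhex-4-enoate (racemic) | CC(=O)C(CC=C(C)C)C(=O)OC | intermediate
4 | methyl 5-methyl-2-{1-[(triisopropylsilyl)oxy]ethylidene}hex-4-enoate (E/Z mixture) | COC(=O)C(CC=C(C)C)=C(C)O[Si](C(C)C)(C(C)C)C(C)C | intermediate
5 | methyl 2-{[(2R)-3,3-dimethyloxiran-2-yl]methyl}-3-[(triisopropylsilyl)oxy]but-2-enoate (E/Z mixture) | COC(=O)C(C[C@H]1OC1(C)C)=C(C)O[Si](C(C)C)(C(C)C)C(C)C | intermediate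
6 | {[2-{[(2R)-3,3-dimethyloxiran-2-yl]methyl}-1-methoxy-3-[(triisopropylsilyl)oxy]buta-1,3-dien-1-yl]oxy}trimethylsilane (ketene-acetal geometry not defined) | C=C(O[Si](C(C)C)(C(C)C)C(C)C)C(C[C@H]1OC1(C)C)=C(OC)O[Si](C)(C)C | intermediate
7 | 4-[(tert-butyldimethylsilyl)oxy]benzaldehyde | O=Cc1ccc(O[Si](C)(C)C(C)(C)C)cc1 | starting material
8 | diethyl {2-[methoxy(methyl)amino]-2-oxoethyl}phosphonate | CCOP(=O)(CC(=O)N(C)OC)OCC | starting material
9 | (2E)-3-{4-[(tert-butyldimethylsilyl)oxy]phenyl}-N-methoxy-N-methylprop-2-enamide | CON(C)C(=O)/C=C/c1ccc(O[Si](C)(C)C(C)(C)C)cc1 | intermediate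
10 | 2-chloro-1,1-dimethoxyethane | COC(CCl)OC | starting material
11 | lithium methoxyacetylide | [Li]C#COC | intermediate
12 | (4E)-5-{4-[(tert-butyldimethylsilyl)oxy]phenyl}-1-methoxypent-4-en-1-yn-3-one | COC#CC(=O)/C=C/c1ccc(O[Si](C)(C)C(C)(C)C)cc1 | intermediate
13 | (2E)-3-{4-[(tert-butyldimethylsilyl)oxy]phenyl}-1-[5-{[(2R)-3,3-dimethyloxiran-2-yl]methyl}-2,6-dimethoxy-4-[(triisopropylsilyl)oxy]-6-[(trimethylsilyl)oxy]cyclohexa-1,4-dien-1-yl]prop-2-en-1-one (epimers at the ketal carbon) | COC1=C(C(=O)/C=C/c2ccc(O[Si](C)(C)C(C)(C)C)cc2)C(OC)(O[Si](C)(C)C)C(C[C@H]2OC2(C)C)=C(O[Si](C(C)C)(C(C)C)C(C)C)C1 | intermediate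
14 | (2E)-3-{4-[(tert-butyldimethylsilyl)oxy]phenyl}-1-[3-{[(2R)-3,3-dimethyloxiran-2-yl]methyl}-2-hydroxy-6-methoxy-4-[(triisopropylsilyl)oxy]phenyl]prop-2-en-1-one | COc1cc(O[Si](C(C)C)(C(C)C)C(C)C)c(C[C@H]2OC2(C)C)c(O)c1C(=O)/C=C/c1ccc(O[Si](C)(C)C(C)(C)C)cc1 | intermediate
15 | (2E)-3-{4-[(tert-butyldimethylsilyl)oxy]phenyl}-1-[(3R)-3-hydroxy-7-methoxy-2,2-dimethyl-5-[(triisopropylsilyl)oxy]-3,4-dihydro-2H-chromen-8-yl]prop-2-en-1-one | COc1cc(O[Si](C(C)C)(C(C)C)C(C)C)c2c(c1C(=O)/C=C/c1ccc(O[Si](C)(C)C(C)(C)C)cc1)OC(C)(C)[C@H](O)C2 | intermediate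
16 | (2E)-1-[(3R)-3,5-dihydroxy-7-methoxy-2,2-dimethyl-3,4-dihydro-2H-chromen-8-yl]-3-(4-hydroxyphenyl)prop-2-en-1-one | COc1cc(O)c2c(c1C(=O)/C=C/c1ccc(O)cc1)OC(C)(C)[C@H](O)C2 | target

**Step count and risks**

Total step count: 8. Longest linear sequence: 6 steps (1 → 2 → 3 → 4 → 7 → 8); the ynone branch is steps 5 and 6.

Steps most likely to fail:

Step 7. The methoxy ynone is an electronically deactivated dienophile that also carries a styryl enone. The mixed ketal may aromatise by losing silanol instead of methanol. 5-exo opening may compete with the 6-endo closure. The fallback sets out from 6 and from 11 (made as in step 6) and comes back at 16. 11 is acylated with N-methoxy-N-methylacetamide F1 to give 4-methoxybut-3-yn-2-one F2, a smaller dienophile with no second π-acceptor. F2 and 6 are heated and then treated with acid as before. This leads through the cycloadduct 1-[5-{[(2R)-3,3-dimethyloxiran-2-yl]methyl}-2,6-dimethoxy-4-[(triisopropylsilyl)oxy]-6-[(trimethylsilyl)oxy]cyclohexa-1,4-dien-1-yl]ethan-1-one F3 and the epoxy phenol 1-[3-{[(2R)-3,3-dimethyloxiran-2-yl]methyl}-2-hydroxy-6-methoxy-4-[(triisopropylsilyl)oxy]phenyl]ethan-1-one F4 to the chromanyl methyl ketone 1-[(3R)-3-hydroxy-7-methoxy-2,2-dimethyl-5-[(triisopropylsilyl)oxy]-3,4-dihydro-2H-chromen-8-yl]ethan-1-one F5. The enone is then built last by Claisen–Schmidt condensation of F5 with aldehyde 7 (KOH, EtOH/H2O, rt). Both aryl silyl ethers are cleaved under these conditions, so 16 is obtained directly.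

Step 6. The 3-methoxy ynone can take up the liberated amines (Et2NH, MeNHOMe) at its β-carbon or hydrate during the quench. The fallback sets out from 9 and comes back at 12. 9 is reduced with iBu2AlH (THF, −78 °C) to (2E)-3-{4-[(tert-butyldimethylsilyl)oxy]phenyl}prop-2-enal F6. 11 adds to F6 to give racemic (4E)-5-{4-[(tert-butyldimethylsilyl)oxy]phenyl}-1-methoxypent-4-en-1-yn-3-ol F7, an alcohol that does not take up amines and can be washed free of them. MnO2 (CH2Cl2, rt) then oxidises the allylic-propargylic alcohol to 12 under neutral conditions.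

Step 3. The dioxirane may attack the silyl enol ether, the enol ether may hydrolyse at pH 10.5, and the ee may fall short. The fallback sets out from 1 and comes back at 5; the stereocentre is brought in with a Sharpless-derived building block instead. 3-Methylbut-2-en-1-ol F8 is epoxidised (Ti(OiPr)4, D-(−)-diisopropyl tartrate, t-BuOOH, 4 Å sieves, −20 °C) and tosylated in situ to [(2R)-3,3-dimethyloxiran-2-yl]methyl 4-methylbenzenesulfonate F9, which is recrystallised to raise the ee. The sodium enolate of 1 (in excess) is C-alkylated with F9 (NaH, NaI cat, THF/DMF) to give methyl 2-acetyl-3-[(2R)-3,3-dimethyloxiran-2-yl]propanoate F10. O-Silylation of F10 (NaH, TIPSOTf, THF, −78 °C) gives 5.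

Further compounds
F1 | step 7 | N-methoxy-N-methylacetamide | CC(=O)N(C)OC
F2 | step 7 | 4-methoxybut-3-yn-2-one | COC#CC(C)=O
F3 | step 7 | 1-[5-{[(2R)-3,3-dimethyloxiran-2-yl]methyl}-2,6-dimethoxy-4-[(triisopropylsilyl)oxy]-6-[(trimethylsilyl)oxy]cyclohexa-1,4-dien-1-yl]ethan-1-one | COC1=C(C(C)=O)C(OC)(O[Si](C)(C)C)C(C[C@H]2OC2(C)C)=C(O[Si](C(C)C)(C(C)C)C(C)C)C1
F4 | step 7 | 1-[3-{[(2R)-3,3-dimethyloxiran-2-yl]methyl}-2-hydroxy-6-methoxy-4-[(triisopropylsilyl)oxy]phenyl]ethan-1-one | COc1cc(O[Si](C(C)C)(C(C)C)C(C)C)c(C[C@H]2OC2(C)C)c(O)c1C(C)=O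
F5 | step 7 | 1-[(3R)-3-hydroxy-7-methoxy-2,2-dimethyl-5-[(triisopropylsilyl)oxy]-3,4-dihydro-2H-chromen-8-yl]ethan-1-one | COc1cc(O[Si](C(C)C)(C(C)C)C(C)C)c2c(c1C(C)=O)OC(C)(C)[C@H](O)C2
F6 | step 6 | (2E)-3-{4-[(tert-butyldimethylsilyl)oxy]phenyl}prop-2-enal | O=C/C=C/c1ccc(O[Si](C)(C)C(C)(C)C)cc1
F7 | step 6 | (4E)-5-{4-[(tert-butyldimethylsilyl)oxy]phenyl}-1-methoxypent-4-en-1-yn-3-ol (racemic) | COC#CC(O)/C=C/c1ccc(O[Si](C)(C)C(C)(C)C)cc1
F8 | step 3 | 3-methylbut-2-en-1-ol | CC(C)=CCO
F9 | step 3 | [(2R)-3,3-dimethyloxiran-2-yl]methyl 4-methylbenzenesulfonate | Cc1ccc(cc1)S(=O)(=O)OC[C@H]1OC1(C)C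
F10 | step 3 | methyl 2-acetyl-3-[(2R)-3,3-dimethyloxiran-2-yl]propanoate | CC(=O)C(C[C@H]1OC1(C)C)C(=O)OC
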